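## Analysis of the target

The target, 6-hydroxy-5-{[4-hydroxy-2-methoxy-6-(methoxymethyl)phenyl]methyl}-8-methoxy-3-methyl-1H-isochromen-1-one, is a 3-methylisocoumarin (benzo ring A fused to an α-pyranone) whose C5 is tied through one CH2 group to a second benzene ring, ring B. It has no stereocentre and no double-bond geometry to set, so the problem is one of regiochemistry and crowding. Ring A carries OH at C6 and OMe at C8; ring B carries the bridging carbon at C1', CH2OMe at C2', OH at C4' and OMe at C6'. Four phenolic oxygens must therefore end up differentiated, two methylated and two free. The bridging carbon has four ortho neighbours (C4a with the peri C4–H, C6–OH, C2'–CH2OMe, C6'–OMe), which makes joining two finished arenes at this carbon unattractive. The sensitive groups are the enol lactone (opened by hydroxide, alkoxides, amines and hard carbon nucleophiles), the benzylic methyl ether, and the electron-rich diarylmethane, which stands acid only for a limited time. The strategy rests on ring B: its methoxy group is ortho and its hydroxyl para to C1'. That is the pattern left when a butadiene with two alkoxy groups on C1 and a silyloxy group on C3 adds to an alkynyl ketone whose carbonyl carbon is the future bridging carbon.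

## Retrosynthetic reasoning

**Target 19 to ketone 16.** The bridging CH2 is traced back to a carbonyl group and the C6 phenol to its methoxymethyl ether. The carbonyl is not needed by the target; it is there because it turns an alkyne into a dienophile. It is removed last by ionic hydrogenation, which is favoured because the cation on this carbon has an ortho and a para oxygen donor on each ring. The forward step must take C=O to CH2 and remove the acetal without touching the lactone or the benzylic ether.

**Ketone 16 to ynone 10 and diene 13.** The C2'–C3' and C1'–C6' bonds of ring B are cut. These are the two bonds a [4+2] cycloaddition makes, and cutting here takes ring B apart completely. The crowded aryl–carbonyl bond is therefore already present in a small, linear precursor and never has to be made between two substituted arenes. The ketene acetal carbon of 13 becomes C6' and keeps one methoxy group; the silyloxy carbon becomes C4'. Both oxygens arrive differentiated. The forward reaction needs the correct orientation of diene and ynone, and the C6 oxygen must be masked so that it cannot add to the ynone.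

**Diene 13 to enone 12 to ketene acetal 11.** The O–Si bond is cut first (silyl dienol ether back to the methyl ketone), then the C2–C3 bond of the enone (C-acylation of the ketene acetal). This gives the diene in two steps from a commercial four-carbon unit.

**Ynone 10 to iodide 8 and alkyne 9.** Both bonds to the ketone carbon are cut, which corresponds to a three-component carbonylative coupling. This is chosen over adding an aryl metal to an acyl derivative because the lactone would not survive hard organometallics, whereas an aryl iodide is an ideal partner for palladium. The forward step must insert the carbonyl unit faster than the alkyne couples directly.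

**Iodide 8 to iodophenol 7 to phenol 6.** The acetal O–CH2 bond and the C5–I bond are cut. The halogen is introduced on the finished isocoumarin and on the free phenol for two reasons. C5 is ortho to the hydroxyl and para to the C8 methoxy group, whereas the only other open ring position, C7, lies between two oxygens. A halogen put on the benzoic acid before annulation would sit next to the one C–H bond the metal has to break in the annulation. The acetal is added only afterwards, so it is exposed to neither the Lewis-acidic annulation nor the acid-assisted iodination.

**Phenol 6 to acid 4 and ylide 3.** The C4–C4a and O2–C3 bonds are cut. The carboxyl group directs a metal to its only free ortho C–H bond (the other ortho position holds the methoxy group). The ylide supplies C4, C3 and the methyl group as a carbene equivalent, and the lactone closes by dehydration. This builds the pyranone in one step on an unhindered C–H bond.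

**Ylide 3 to salt 1.** The C–C bond between the ylide carbon and the acetyl group is cut (acylation of the methylide 2).

## Alternatives that were turned down

**Alternative 1:** The disconnection cuts C4–C4a and C1–C8a of ring A in a compound in which the two arenes are already joined through CH2. In the forward step a hindered lithium amide would turn a ring A bromide into the C4a–C8a aryne. Lithiated dimethyl malonate A2 would add at C4a, and the aryl anion at C8a would attack an ester carbonyl and open the four-membered alkoxide. The net result is insertion into a C–C bond of the malonate, giving the homophthalate methyl 6-methoxy-2-(2-methoxy-2-oxoethyl)-3-{[2-methoxy-6-(methoxymethyl)-4-(triisopropylsilyloxy)phenyl]methyl}-4-(triisopropylsilyloxy)benzoate A1.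
- In its favour: both carbons flanking ring A arrive in one operation, the C8 methoxy group steers the carbanion to the distal aryne carbon, and the bridge is already a CH2 group. No late deoxygenation is needed, and on that point it is stronger than the chosen route.
- Against it: the step closes no ring and sets no oxygen. The carbanion must attack the aryne carbon next to the bulky benzyl group. The strong base meets a doubly benzylic CH2 and a benzylic ether. A1 still needs several steps (hydrolysis, acylation with decarboxylation, lactonisation, two desilylations) to become the 3-methylpyranone. The diarylmethane bromide must first be assembled from two separately made, fully substituted arenes, which is the crowded union the chosen route avoids.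
- In place of the ready-made CH2 bridge, the chosen strategy offers a key step that closes ring B and fixes its oxygen pattern at once.

**Alternative 2:** The disconnection cuts C4a–C8a, so ring A is made from a pyranone carrying a polycarbonyl side chain. In the forward step a magnesium alkoxide in its alcohol would open the pyranone to an ester dienolate, whose carbon (future C8a) adds to the side-chain ketone (future C4a). Dehydration would give methyl 4-hydroxy-2-methoxy-5-{[2-methoxy-6-(methoxymethyl)-4-(methoxymethoxy)phenyl]methyl}-6-[(2-methyl-1,3-dioxolan-2-yl)methyl]benzoate A3.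
- In its favour: the closure is mild and follows the biosynthetic logic. Ring A is born with its oxygens differentiated, the bridge is made early by alkylation at an sp3 carbon, and A3 is only an acid treatment (ketal off, enol lactone closed, acetal off) from the target. On endgame simplicity it is at least as good as the chosen route.
- Against it: the open-chain precursor takes many steps to assemble and can cyclise in other ways (Claisen instead of aldol, re-closure to a pyranone, retro-Claisen cleavage at the benzylated dicarbonyl carbon). The bulky benzyl group sits on the carbon between the reacting centres. Ring B must be made separately as a benzyl electrophile with its own 2-OMe/4-O/6-CH2OMe regiochemistry problem.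
- The chosen strategy makes ring B in one step from a two-step diene and makes ring A in one catalytic step, so it is clearly shorter.

**Alternative 3:** The disconnection cuts C6–C7 of ring A; the pyranone is kept from 3-acetyl-4-hydroxy-6-methyl-2H-pyran-2-one A5. In the forward step a carboxylic acid on the future C5, activated as a mixed anhydride with a tertiary amine, would give a ketene at C6. Together with the pyranone C4a=C8a bond and a methyl enol ether (C8=C7) it would undergo a thermal six-electron electrocyclisation and tautomerise to 6-hydroxy-8-methoxy-5-{[2-methoxy-6-(methoxymethyl)-4-(methoxymethoxy)phenyl]methyl}-3-methyl-1H-isochromen-1-one A4.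
- In its favour: the closure is regiochemically unambiguous and redox-neutral, the lactone comes from a cheap template, and A4 is one deprotection from the target. It needs no ketone reduction, which makes it the strongest of the three at the end.
- Against it: the precursor is costly. The C4 hydroxyl of A5 must be replaced by a carbon chain, the acetyl group converted into an acid-sensitive enol ether, and the α-carbon of the acid alkylated with a di-ortho-substituted ring B benzyl halide that again needs its own synthesis. The α-branched ketene next to a tetrasubstituted double bond may dimerise or be trapped before it cyclises.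
- The chosen strategy accepts one late reduction and in return needs no separate ring B synthesis and keeps the uncertain step on simple, quickly made partners.

Key step: step 8

Remark on the chemistry: the target is achiral; carbinol 18 is the only compound on the route with a stereogenic carbon and forms as a transient racemate.

## Route

Step 1
Reactants: 1 trimethylsulfoxonium iodide
Product: 3 1-[dimethyl(oxo)-λ6-sulfanylidene]propan-2-one, via dimethylsulfoxonium methylide 2 (not isolated)
Conditions: KOtBu, THF, reflux; then AcCl (0.33 equiv), 0 °C to rt
Reagents that add atoms: acetyl chloride, CC(=O)Cl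
Why: Deprotonation gives the Corey–Chaykovsky methylide, which is C-acylated by the acid chloride; a second equivalent of methylide removes the now acidic proton, so the carbonyl-stabilised ylide is the resting product.

Step 2
Reactants: 4 4-hydroxy-2-methoxybenzoic acid; 3 1-[dimethyl(oxo)-λ6-sulfanylidene]propan-2-one
Product: 6 6-hydroxy-8-methoxy-3-methyl-1H-isochromen-1-one, via 4-hydroxy-2-methoxy-6-(2-oxopropyl)benzoic acid 5 (not isolated)
Conditions: [Cp*RhCl2]2 (4 mol%), AgSbF6 (16 mol%), NaOAc (1 equiv), CF3CH2OH, 80 °C; then TsOH·H2O (cat.), PhMe, 90 °C
Reagents that add atoms: none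
Why: Carboxylate-directed C–H metalation by trivalent rhodium at C6 (the only free ortho position), carbene formation from the ylide with loss of the sulfoxide, migratory insertion and protodemetalation give the ortho-acetonyl acid, which closes to the enol lactone by dehydration; this is the known C–H acylmethylation/annulation of benzoic acids with sulfoxonium ylides, here on an unhindered C–H bond.

Step 3
Reactants: 6 6-hydroxy-8-methoxy-3-methyl-1H-isochromen-1-one
Product: 7 6-hydroxy-5-iodo-8-methoxy-3-methyl-1H-isochromen-1-one
Conditions: NIS (1.0 equiv), TsOH·H2O (10 mol%), MeCN, 0 °C to rt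
Reagents that add atoms: N-iodosuccinimide, O=C1CCC(=O)N1I
Why: Electrophilic aromatic iodination of a phenol; C5 is ortho to the hydroxyl, para to the C8 methoxy group and the naphthol-like alpha position, whereas C7 lies between two oxygens and the enol-lactone carbon C4 is far less nucleophilic than the phenol ring.

Step 4
Reactants: 7 6-hydroxy-5-iodo-8-methoxy-3-methyl-1H-isochromen-1-one
Product: 8 5-iodo-8-methoxy-6-(methoxymethoxy)-3-methyl-1H-isochromen-1-one
Conditions: MOMCl, iPr2NEt, CH2Cl2, 0 °C to rt
Reagents that add atoms: chloromethyl methyl ether, COCCl
Why: O-alkylation of the acidic phenol by the small α-chloro ether under amine base; the acetal masks O6 for the ynone stage and is removed by the acid of the last step.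

Step 5
Reactants: 8 5-iodo-8-methoxy-6-(methoxymethoxy)-3-methyl-1H-isochromen-1-one; 9 3-methoxyprop-1-yne
Product: 10 8-methoxy-5-(4-methoxybut-2-ynoyl)-6-(methoxymethoxy)-3-methyl-1H-isochromen-1-one
Conditions: PdCl2(PPh3)2 (5 mol%), CuI (2 mol%), Et3N, THF, CO (1 atm), rt to 45 °C
Reagents that add atoms: carbon monoxide, [C-]#[O+]
Why: Carbonylative Sonogashira coupling: oxidative addition of the aryl iodide to zerovalent palladium, CO insertion to the aroyl complex, transfer of the copper acetylide and reductive elimination; the two ortho substituents retard direct alkynylation more than CO insertion, and the mild amine base leaves lactone and acetal alone.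

Step 6
Reactants: 11 1,1-dimethoxyethene
Product: 12 4,4-dimethoxybut-3-en-2-one
Conditions: AcCl, pyridine, Et2O, 0 °C to rt
Reagents that add atoms: acetyl chloride, CC(=O)Cl
Why: The nucleophilic carbon of the ketene acetal is acylated and the oxocarbenium ion loses a proton to pyridine (addition–elimination), the standard entry to β,β-dialkoxy enones.

Step 7
Reactants: 12 4,4-dimethoxybut-3-en-2-one
Product: 13 1,1-dimethoxy-3-(trimethylsilyloxy)buta-1,3-diene
Conditions: TMSOTf, Et3N, Et2O, 0 °C
Reagents that add atoms: trimethylsilyl trifluoromethanesulfonate, C[Si](C)(C)OS(=O)(=O)C(F)(F)F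
Why: Soft enolisation toward the methyl group and O-silylation give the cross-conjugated silyl dienol ether, as for other 1-alkoxy-3-silyloxybutadienes; the diene is used without chromatography.

Step 8
Reactants: 10 8-methoxy-5-(4-methoxybut-2-ynoyl)-6-(methoxymethoxy)-3-methyl-1H-isochromen-1-one; 13 1,1-dimethoxy-3-(trimethylsilyloxy)buta-1,3-diene
Product: 16 5-[4-hydroxy-2-methoxy-6-(methoxymethyl)benzoyl]-8-methoxy-6-(methoxymethoxy)-3-methyl-1H-isochromen-1-one, via ketal cycloadduct 14 (not isolated), via aryl trimethylsilyl ether 15 (not isolated)
Conditions: 13 (3 equiv), PhMe, 110 °C (sealed tube); then 0.5 M HCl, THF, 0 °C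
Reagents that add atoms: none
Why: Diene 13 has both donors reinforcing its unsubstituted CH2 terminus and ynone 10 is most electrophilic at the alkyne carbon beta to the carbonyl, so they combine in a normal-demand, strongly asynchronous Diels–Alder reaction in which the CH2 terminus bonds to the beta carbon (C2'–C3') and the ketene acetal carbon to the alpha carbon (C1'–C6'). Ring B is thereby closed as a six-membered carbocycle by intermolecular [4+2] cycloaddition, giving the 1,4-cyclohexadiene ketal 14. One methoxy group of the ketal then ionises with help from the second oxygen and the silyl enol ether, and loss of a proton from the doubly allylic CH2 (C3') aromatises the ring to the silyl ether 15, from which dilute acid frees the C4' phenol. The closest known reaction is the cycloaddition of 1,1-dialkoxy-3-silyloxybutadienes with acetylenic ketones and esters, which gives resorcinol monoalkyl ethers in one operation. No stereocentre survives, because both sp3 carbons of 14 become aromatic. The step needs regioselectivity (OMe ortho and OH para to the acyl-bearing carbon), which the matched polarisation of the two partners secures, and chemoselectivity for the ynone over the enol-lactone double bond and the lactone carbonyl, neither of which is activated toward an electron-rich diene. The acetal on O6 keeps that oxygen from adding to the ynone and closing a chromone, and the twist of the di-ortho-substituted aryl group out of the carbonyl plane leaves the C=O conjugated with the alkyne.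

Step 9
Reactants: 16 5-[4-hydroxy-2-methoxy-6-(methoxymethyl)benzoyl]-8-methoxy-6-(methoxymethoxy)-3-methyl-1H-isochromen-1-one
Product: 19 6-hydroxy-5-{[4-hydroxy-2-methoxy-6-(methoxymethyl)phenyl]methyl}-8-methoxy-3-methyl-1H-isochromen-1-one, via free phenol ketone 17 (not isolated), via diarylcarbinol 18 (not isolated)
Conditions: Et3SiH (6 equiv), CF3CO2H/CH2Cl2 (1:2), 0 °C to rt
Reagents that add atoms: none
Why: Ionic hydrogenation: the acid cleaves the acetal (the methoxymethyl cation is reduced by the silane) and protonates the ketone, whose cation has an ortho and a para oxygen donor on each ring, and the silane delivers hydride twice (ketone to carbinol 18, then ionisation and reduction to CH2); the CH2OMe group is meta to both oxygens of ring B and is not ionised, and the enol lactone would give only a poorly stabilised acyloxy cation on protonation and is left alone.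

## Compound list

1 | trimethylsulfoxonium iodide | C[S+](C)(C)=O.[I-] | starting material
2 | dimethylsulfoxonium methylide | C=S(C)(C)=O | intermediate
3 | 1-[dimethyl(oxo)-λ6-sulfanylidene]propan-2-one | CC(=O)C=S(C)(C)=O | intermediate
4 | 4-hydroxy-2-methoxybenzoic acid | COc1cc(O)ccc1C(=O)O | starting material
5 | 4-hydroxy-2-methoxy-6-(2-oxopropyl)benzoic acid | CC(=O)Cc1cc(O)cc(OC)c1C(=O)O | intermediate
6 | 6-hydroxy-8-methoxy-3-methyl-1H-isochromen-1-one | COc1cc(O)cc2cc(C)oc(=O)c12 | intermediate
7 | 6-hydroxy-5-iodo-8-methoxy-3-methyl-1H-isochromen-1-one | COc1cc(O)c(I)c2cc(C)oc(=O)c12 | intermediate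
8 | 5-iodo-8-methoxy-6-(methoxymethoxy)-3-methyl-1H-isochromen-1-one | COCOc1cc(OC)c2c(=O)oc(C)cc2c1I | intermediate
9 | 3-methoxyprop-1-yne | COCC#C | starting material
10 | 8-methoxy-5-(4-methoxybut-2-ynoyl)-6-(methoxymethoxy)-3-methyl-1H-isochromen-1-one | COCC#CC(=O)c1c(OCOC)cc(OC)c2c(=O)oc(C)cc12 | intermediate
11 | 1,1-dimethoxyethene | C=C(OC)OC | starting material
12 | 4,4-dimethoxybut-3-en-2-one | CC(=O)C=C(OC)OC | intermediate
13 | 1,1-dimethoxy-3-(trimethylsilyloxy)buta-1,3-diene | COC(OC)=CC(=C)O[Si](C)(C)C | intermediate
14 | 5-{[6,6-dimethoxy-2-(methoxymethyl)-4-(trimethylsilyloxy)cyclohexa-1,4-dien-1-yl]carbonyl}-8-methoxy-6-(methoxymethoxy)-3-methyl-1H-isochromen-1-one | COCC1=C(C(=O)c2c(OCOC)cc(OC)c3c(=O)oc(C)cc23)C(OC)(OC)C=C(O[Si](C)(C)C)C1 | intermediate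
15 | 8-methoxy-5-[2-methoxy-6-(methoxymethyl)-4-(trimethylsilyloxy)benzoyl]-6-(methoxymethoxy)-3-methyl-1H-isochromen-1-one | COCc1cc(O[Si](C)(C)C)cc(OC)c1C(=O)c1c(OCOC)cc(OC)c2c(=O)oc(C)cc12 | intermediate
16 | 5-[4-hydroxy-2-methoxy-6-(methoxymethyl)benzoyl]-8-methoxy-6-(methoxymethoxy)-3-methyl-1H-isochromen-1-one | COCc1cc(O)cc(OC)c1C(=O)c1c(OCOC)cc(OC)c2c(=O)oc(C)cc12 | intermediate
17 | 6-hydroxy-5-[4-hydroxy-2-methoxy-6-(methoxymethyl)benzoyl]-8-methoxy-3-methyl-1H-isochromen-1-one | COCc1cc(O)cc(OC)c1C(=O)c1c(O)cc(OC)c2c(=O)oc(C)cc12 | intermediate
18 | 6-hydroxy-5-{hydroxy[4-hydroxy-2-methoxy-6-(methoxymethyl)phenyl]methyl}-8-methoxy-3-methyl-1H-isochromen-1-one (racemic) | COCc1cc(O)cc(OC)c1C(O)c1c(O)cc(OC)c2c(=O)oc(C)cc12 | intermediate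
19 | 6-hydroxy-5-{[4-hydroxy-2-methoxy-6-(methoxymethyl)phenyl]methyl}-8-methoxy-3-methyl-1H-isochromen-1-one | COCc1cc(O)cc(OC)c1Cc1c(O)cc(OC)c2c(=O)oc(C)cc12 | target

## Step count and least certain steps

Total: 9 steps. Longest linear sequence: 7 steps (steps 1, 2, 3, 4, 5, 8 and 9; six of them from acid 4).

**Step 8 (key step).** The most likely failure is a cycloaddition too slow to compete with thermal decay or desilylation of the diene, because the alkyne is disubstituted and its carbonyl group is shielded by a di-ortho-substituted aryl ring. The reaction may also stop after the first C–C bond without closing the ring. Fallback, from 12 and 10, returning at 16: the same two bonds are made by a stepwise anionic annulation. Enone 12 is deprotonated at its methyl group (LiN(iPr)2, THF, −78 °C) to lithium 4,4-dimethoxybuta-1,3-dien-2-olate F1, which adds in Michael fashion to the beta carbon of ynone 10. This gives lithium 1-[8-methoxy-6-(methoxymethoxy)-3-methyl-1-oxo-1H-isochromen-5-yl]-7,7-dimethoxy-3-(methoxymethyl)-5-oxohepta-1,2,6-trien-1-olate F2. On warming, its alpha carbon adds to the ketene acetal carbon, methoxide is expelled, and the cyclohexadienone tautomerises to the phenoxide, which is protonated to 16 at work-up.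

**Step 9.** The diaryl cation may be captured by the neighbouring CH2OMe oxygen, followed by loss of the O-methyl group. The reduction may stall at the carbinol stage because four ortho substituents shield the carbon. Prolonged exposure to acid may cleave the aryl–CH2 bond. Fallback, from 16, returning at 19: the carbonyl is removed through an ortho-quinone methide under basic hydride conditions instead of through a cation.
- The acetal is removed (HCl, MeOH, 40 °C) and 17 is isolated.
- Both phenols are converted (Boc2O, DMAP cat., iPr2NEt, CH2Cl2) into 5-{4-[(tert-butoxycarbonyl)oxy]-2-methoxy-6-(methoxymethyl)benzoyl}-8-methoxy-3-methyl-1-oxo-1H-isochromen-6-yl tert-butyl carbonate F3.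
- NaBH4 in THF/H2O at 0 °C adds hydride to the ketone; the alkoxide takes over the neighbouring carbonate, tert-butyl carbonate is expelled and the ortho-quinone methide is reduced. This gives tert-butyl 4-[(6-hydroxy-8-methoxy-3-methyl-1-oxo-1H-isochromen-5-yl)methyl]-3-methoxy-5-(methoxymethyl)phenyl carbonate F4.
- Brief CF3CO2H/Et3SiH in CH2Cl2 at 0 °C removes the remaining carbonate and gives 19.

**Step 5.** The alkyne may couple to the aryl group without uptake of CO, the alkyne may dimerise oxidatively, or turnover may be slow at the di-ortho-substituted arylpalladium stage. Fallback, from 8 and 9, returning at 10: a polar route without palladium or CO.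
- Iodine–magnesium exchange on 8 (iPrMgCl·LiCl, THF, −40 °C) gives chlorido[8-methoxy-6-(methoxymethoxy)-3-methyl-1-oxo-1H-isochromen-5-yl]magnesium F5.
- Alkyne 9 is formylated (n-BuLi, THF, −78 °C; DMF; KH2PO4 quench) to 4-methoxybut-2-ynal F6.
- Addition of F5 to F6 gives racemic 5-(1-hydroxy-4-methoxybut-2-yn-1-yl)-8-methoxy-6-(methoxymethoxy)-3-methyl-1H-isochromen-1-one F7.
- MnO2 in CH2Cl2 oxidises F7 to 10.

**Step 2.** The protonated ylide may alkylate the carboxylate oxygen instead of the ring, and the electron-rich acid may lose CO2 on heating with the metal salts. Fallback, from 4 and 3, returning at 6: the directing group is changed to an amide, so that no free carboxylate is present and ring closure occurs by acyl transfer.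
- Acid 4 is converted (MeONH2·HCl, EDC·HCl, iPr2NEt, CH2Cl2) into 4-hydroxy-N,2-dimethoxybenzamide F8.
- Under [Cp*RhCl2]2/AgSbF6 with a carboxylic acid additive, F8 and ylide 3 give 4-hydroxy-N,2-dimethoxy-6-(2-oxopropyl)benzamide F9.
- The ketone enol oxygen of F9 closes onto the amide carbonyl with loss of the alkoxyamine to give 6.

## Further compounds

F1 | step 8 | lithium 4,4-dimethoxybuta-1,3-dien-2-olate | [Li+].[O-]C(=C)C=C(OC)OC
F2 | step 8 | lithium 1-[8-methoxy-6-(methoxymethoxy)-3-methyl-1-oxo-1H-isochromen-5-yl]-7,7-dimethoxy-3-(methoxymethyl)-5-oxohepta-1,2,6-trien-1-olate | [Li+].COCC(CC(=O)C=C(OC)OC)=C=C([O-])c1c(OCOC)cc(OC)c2c(=O)oc(C)cc12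
F3 | step 9 | 5-{4-[(tert-butoxycarbonyl)oxy]-2-methoxy-6-(methoxymethyl)benzoyl}-8-methoxy-3-methyl-1-oxo-1H-isochromen-6-yl tert-butyl carbonate | COCc1cc(OC(=O)OC(C)(C)C)cc(OC)c1C(=O)c1c(OC(=O)OC(C)(C)C)cc(OC)c2c(=O)oc(C)cc12
F4 | step 9 | tert-butyl 4-[(6-hydroxy-8-methoxy-3-methyl-1-oxo-1H-isochromen-5-yl)methyl]-3-methoxy-5-(methoxymethyl)phenyl carbonate | COCc1cc(OC(=O)OC(C)(C)C)cc(OC)c1Cc1c(O)cc(OC)c2c(=O)oc(C)cc12
F5 | step 5 | chlorido[8-methoxy-6-(methoxymethoxy)-3-methyl-1-oxo-1H-isochromen-5-yl]magnesium | COCOc1cc(OC)c2c(=O)oc(C)cc2c1[Mg]Cl
F6 | step 5 | 4-methoxybut-2-ynal | COCC#CC=O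
F7 | step 5 | 5-(1-hydroxy-4-methoxybut-2-yn-1-yl)-8-methoxy-6-(methoxymethoxy)-3-methyl-1H-isochromen-1-one (racemic) | COCC#CC(O)c1c(OCOC)cc(OC)c2c(=O)oc(C)cc12
F8 | step 2 | 4-hydroxy-N,2-dimethoxybenzamide | CONC(=O)c1ccc(O)cc1OC
F9 | step 2 | 4-hydroxy-N,2-dimethoxy-6-(2-oxopropyl)benzamide | CONC(=O)c1c(CC(C)=O)cc(O)cc1OC
A1 | alternative 1 | methyl 6-methoxy-2-(2-methoxy-2-oxoethyl)-3-{[2-methoxy-6-(methoxymethyl)-4-(triisopropylsilyloxy)phenyl]methyl}-4-(triisopropylsilyloxy)benzoate | COC(=O)Cc1c(Cc2c(COC)cc(O[Si](C(C)C)(C(C)C)C(C)C)cc2OC)c(O[Si](C(C)C)(C(C)C)C(C)C)cc(OC)c1C(=O)OC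
A2 | alternative 1 | dimethyl malonate | COC(=O)CC(=O)OC
A3 | alternative 2 | methyl 4-hydroxy-2-methoxy-5-{[2-methoxy-6-(methoxymethyl)-4-(methoxymethoxy)phenyl]methyl}-6-[(2-methyl-1,3-dioxolan-2-yl)methyl]benzoate | COC(=O)c1c(OC)cc(O)c(Cc2c(COC)cc(OCOC)cc2OC)c1CC1(C)OCCO1
A4 | alternative 3 | 6-hydroxy-8-methoxy-5-{[2-methoxy-6-(methoxymethyl)-4-(methoxymethoxy)phenyl]methyl}-3-methyl-1H-isochromen-1-one | COCc1cc(OCOC)cc(OC)c1Cc1c(O)cc(OC)c2c(=O)oc(C)cc12
A5 | alternative 3 | 3-acetyl-4-hydroxy-6-methyl-2H-pyran-2-one | CC(=O)c1c(O)cc(C)oc1=O
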